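1. The three ester C–O bonds are cut one at a time. A single amino alcohol (the C6 epimer of the ester units) is attached by three separate Mitsunobu inversions to a cyclobutane core whose carboxyl groups are released in turn: allyl ester at the quaternary carbon, tert-butyl ester at C3, tert-butyl enoate of the side chain.
2. In each octahydrocyclopenta[c]pyridine unit (N2, C1, C3, C4–CH3, C4a, C5, C6–O, C7–CH3, C7a), C4 is bonded to the ring-fusion carbon C4a, which is β to the C6 oxygen. The C4–C4a bond is therefore cut to an N-(2-chloroallyl) group (C3, C4, CH3) and a C6-keto C5=C4a cyclopentenone; C1–C7a is cut to an α-amino radical and a 4-silyloxycyclopentenone.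
3. Forward, amino alcohol: the cyclopentenone comes first (Piancatelli), then Giese addition (C7a, C7), elimination, hydrogen-atom-transfer closure of the piperidine ring (C4a), dechlorination (C4) and LiAlH4 (C6, N–CH3).
4. The chlorine on the allyl donor is deliberate: a plain allyl group would have to set C4 during ring closure, where the methyl group should prefer the convex face (trans to C5, the wrong epimer). With chlorine, C4–H is delivered afterwards on the convex face.
5. Cyclobutane core: the C(aryl)–C(CO2R) bond is cut to a pyrrolidine (nitrogen extrusion), made by AgOAc/QUINAP (3+2) cycloaddition of a vanillin-derived imino ester with a γ-silyloxy crotonate. A temporary γ-lactone corrects one centre and directs the quaternary methylation; the side chain comes from a B-alkyl Suzuki coupling.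
6. Stereochemistry: lipase resolution of the hydroxyenone relays to C7a, C7, C4a, C4 and C6. AgOAc/QUINAP fixes the pyrrolidine, whose 2,5-cis relation becomes the cis aryl/ester pair of the cyclobutane.

Key step: step 8

Remark: the lipase (step 4) that furnishes the (S)-alcohol is the one used. The QUINAP enantiomer (step 14) is chosen to give the stated absolute configuration; whatever its hand, that enantiomer of ligand is used.

**Amino alcohol**

Step 1
Reactants: 1 tert-butyl glycinate; 2 2,3-dichloroprop-1-ene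
Product: 4 tert-butyl N-(2-chloroprop-2-en-1-yl)-N-(methoxycarbonyl)glycinate, via tert-butyl N-(2-chloroprop-2-en-1-yl)glycinate 3 (not isolated)
Conditions: 1 (3 equiv), K2CO3, MeCN, 50 °C; then ClCO2Me, 0 °C to rt
Reagents that add atoms: methyl chloroformate, COC(=O)Cl
Why: SN2 N-alkylation of the primary amine at the allylic chloride (the vinylic chloride is inert and excess amine limits dialkylation), followed by carbamate formation.

Step 2
Reactants: 4 tert-butyl N-(2-chloroprop-2-en-1-yl)-N-(methoxycarbonyl)glycinate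
Product: 5 N-(2-chloroprop-2-en-1-yl)-N-(methoxycarbonyl)glycine
Conditions: TFA, CH2Cl2, rt
Reagents that add atoms: none
Why: Acidolysis of the tert-butyl ester through the tert-butyl cation leaves the methyl carbamate and the vinyl chloride untouched.

Step 3
Reactants: 6 1-(furan-2-yl)ethanol (racemic)
Product: 8 rac-4-hydroxy-2-methylcyclopent-2-en-1-one, via trans-4-hydroxy-5-methylcyclopent-2-en-1-one 7 (not isolated)
Conditions: H2O, KH2PO4/H3PO4 buffer (pH 4), 100 °C; then K2HPO4 to pH 8, 60 °C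
Reagents that add atoms: water, O
Why: Piancatelli rearrangement (furyl cation, water addition, ring opening, 4π conrotatory closure) gives the trans-4-hydroxy-5-methyl enone, which isomerises under mild base to the more substituted 2-methyl enone.

Step 4
Reactants: 8 rac-4-hydroxy-2-methylcyclopent-2-en-1-one
Product: 9 (S)-4-hydroxy-2-methylcyclopent-2-en-1-one
Conditions: immobilised lipase (chosen by screening to leave 9), vinyl acetate, MTBE, 30 °C, stopped when the fast enantiomer is consumed; chromatography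
Reagents that add atoms: none
Why: Lipase-catalysed kinetic resolution by transesterification has to acetylate the (R)-alcohol and leave the (S)-alcohol, whose carbinol centre later controls C7a.

Step 5
Reactants: 9 (S)-4-hydroxy-2-methylcyclopent-2-en-1-one
Product: 10 (S)-4-[(tert-butyldimethylsilyl)oxy]-2-methylcyclopent-2-en-1-one
Conditions: TBSCl, imidazole, DMF, 0 °C to rt
Reagents that add atoms: tert-butyldimethylsilyl chloride, CC(C)(C)[Si](C)(C)Cl
Why: Standard silylation gives a bulky ether that shields one face of the enone and is too poor a leaving group to eliminate under the next step.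

Step 6
Reactants: 10 (S)-4-[(tert-butyldimethylsilyl)oxy]-2-methylcyclopent-2-en-1-one; 5 N-(2-chloroprop-2-en-1-yl)-N-(methoxycarbonyl)glycine
Product: 11 methyl N-(2-chloroprop-2-en-1-yl)-N-{[(1R,2S,5S)-2-[(tert-butyldimethylsilyl)oxy]-5-methyl-4-oxocyclopentyl]methyl}carbamate
Conditions: Ir[dF(CF3)ppy]2(dtbbpy)PF6 (1 mol%), K2HPO4, DMF, blue LEDs, rt, degassed
Reagents that add atoms: none
Why: Photoredox decarboxylative Giese addition: the carboxylate is oxidised, CO2 is lost and the α-amino radical adds to the enone β-carbon anti to the silyloxy group (sets C7a); the α-keto radical is reduced and protonated, and any cis-methyl epimer converges in step 7.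

Step 7
Reactants: 11 methyl N-(2-chloroprop-2-en-1-yl)-N-{[(1R,2S,5S)-2-[(tert-butyldimethylsilyl)oxy]-5-methyl-4-oxocyclopentyl]methyl}carbamate
Product: 12 methyl N-(2-chloroprop-2-en-1-yl)-N-{[(1R,5S)-5-methyl-4-oxocyclopent-2-en-1-yl]methyl}carbamate
Conditions: DBU, CH2Cl2, 0 °C to rt, short reaction time
Reagents that add atoms: none
Why: E1cB loss of silanol from the β-silyloxy ketone gives the C5=C4a enone, and the α-methyl centre (C7) equilibrates to the trans isomer; brief exposure to base avoids migration of the double bond.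

Step 8
Reactants: 12 methyl N-(2-chloroprop-2-en-1-yl)-N-{[(1R,5S)-5-methyl-4-oxocyclopent-2-en-1-yl]methyl}carbamate
Product: 13 methyl 4-chloro-4,7-dimethyl-6-oxooctahydro-2H-cyclopenta[c]pyridine-2-carboxylate (cis-fused; C4a, C7, C7a as in 14; both C4 epimers)
Conditions: Fe(acac)3 (30 mol%), PhSiH3 (2.5 equiv), EtOH/ethylene glycol 5:1, 0.02 M, 60 °C
Reagents that add atoms: none
Why: An iron hydride formed from Fe(acac)3 and PhSiH3 transfers a hydrogen atom to the CH2 terminus of the 2-chloroallyl group, the tertiary α-chloroalkyl radical at C4 adds to the enone β-carbon C4a, and the α-keto radical at C5 is reduced by divalent iron to the enolate and protonated by ethanol. The closest known reaction type is the iron-hydride reductive coupling of heteroatom-substituted olefins (vinyl halides included) with enones, of which ring-forming versions are known. The piperidine ring closes in the 6-exo-trig mode. C4a is controlled by the tether: C1 sits on the face of the cyclopentenone opposite the C7 methyl group and can deliver C4 only to that face, so the ring fusion is cis; C4 forms as a mixture of chloride epimers, which is intended, because a secondary radical from an unsubstituted allyl group would close through the chair-like arrangement with C3 outside the five-membered ring and its methyl group pseudo-equatorial on the convex face, trans to C5 and opposite to the target. The step needs hydrogen-atom transfer to the chloroalkene and not to the enone, which the fast intramolecular capture of the C4 radical, excess silane and high dilution should secure; C7 and C7a are not touched.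

Step 9
Reactants: 13 methyl 4-chloro-4,7-dimethyl-6-oxooctahydro-2H-cyclopenta[c]pyridine-2-carboxylate
Product: 14 methyl (4R,4aS,7S,7aR)-4,7-dimethyl-6-oxooctahydro-2H-cyclopenta[c]pyridine-2-carboxylate
Conditions: Bu3SnH, AIBN, toluene, 100 °C
Reagents that add atoms: none
Why: Radical dehalogenation: both chloride epimers give the same planar tertiary C4 radical, which should take hydrogen from Bu3SnH on the convex face, anti to the C4a–C5 bond, placing the methyl group cis to C5 (4R), the same sense as a convex-face hydrogenation.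

Step 10
Reactants: 14 methyl (4R,4aS,7S,7aR)-4,7-dimethyl-6-oxooctahydro-2H-cyclopenta[c]pyridine-2-carboxylate
Product: 15 (4R,4aS,6S,7S,7aR)-2,4,7-trimethyloctahydro-1H-cyclopenta[c]pyridin-6-ol
Conditions: LiAlH4, THF, 0 °C to reflux
Reagents that add atoms: none
Why: LiAlH4 reduces the carbamate to N-methyl and adds hydride to the ketone from the convex face (the side of H4a and H7a), giving the 6S alcohol with the hydroxyl trans to the C7 methyl group, the C6 epimer of the ester units.

**Cyclobutane core**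

Step 11
Reactants: 16 vanillin
Product: 17 4-(benzyloxy)-3-methoxybenzaldehyde
Conditions: BnBr, K2CO3, DMF, rt
Reagents that add atoms: benzyl bromide, BrCc1ccccc1
Why: Williamson etherification; the benzyl ether survives hypervalent iodine, strong base, Pd(PPh3)4, Pd(dppf)Cl2 and TFA and keeps the phenol out of the Mitsunobu steps.

Step 12
Reactants: 17 4-(benzyloxy)-3-methoxybenzaldehyde; 1 tert-butyl glycinate
Product: 18 tert-butyl (E)-N-[4-(benzyloxy)-3-methoxybenzylidene]glycinate
Conditions: MgSO4, CH2Cl2, rt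
Reagents that add atoms: none
Why: Imine condensation driven by the drying agent gives the azomethine ylide precursor.

Step 13
Reactants: 19 (tert-butyldimethylsilyloxy)acetaldehyde; 20 methyl (triphenyl-λ5-phosphanylidene)acetate
Product: 21 methyl (E)-4-[(tert-butyldimethylsilyl)oxy]but-2-enoate
Conditions: CH2Cl2, rt
Reagents that add atoms: none
Why: Wittig olefination with a stabilised ylide gives the E-enoate.

Step 14
Reactants: 18 tert-butyl (E)-N-[4-(benzyloxy)-3-methoxybenzylidene]glycinate; 21 methyl (E)-4-[(tert-butyldimethylsilyl)oxy]but-2-enoate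
Product: 22 2-tert-butyl 4-methyl (2R,3R,4R,5S)-5-[4-(benzyloxy)-3-methoxyphenyl]-3-{[(tert-butyldimethylsilyl)oxy]methyl}pyrrolidine-2,4-dicarboxylate
Conditions: AgOAc (5 mol%), QUINAP (5.5 mol%), i-Pr2NEt (10 mol%), THF, −20 °C to rt
Reagents that add atoms: none
Why: Catalytic asymmetric (3+2) cycloaddition of the N-metalated azomethine ylide: the W-shaped ylide sets aryl and tert-butyl ester 2,5-cis, the endo transition state puts the methyl ester cis to the aryl group, the E-alkene puts CH2OTBS trans to both esters, and the ligand sets the absolute sense.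

Step 15
Reactants: 22 2-tert-butyl 4-methyl (2R,3R,4R,5S)-5-[4-(benzyloxy)-3-methoxyphenyl]-3-{[(tert-butyldimethylsilyl)oxy]methyl}pyrrolidine-2,4-dicarboxylate
Product: 24 tert-butyl 6-[4-(benzyloxy)-3-methoxyphenyl]-1-oxohexahydro-1H-furo[3,4-c]pyrrole-4-carboxylate (cis-fused lactone; aryl cis to the ester; both trans to the lactone ring), via the 3-(hydroxymethyl)pyrrolidine diester 23 (not isolated)
Conditions: HF·pyridine, THF, 0 °C to rt; NaHCO3 wash; then NaOMe (0.5 equiv), MeOH, 40 °C; AcOH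
Reagents that add atoms: none
Why: After desilylation, methoxide epimerises the carbon α to the methyl ester, and only the epimer with the ester cis to CH2OH can close the γ-lactone, which drains the equilibrium; the hindered tert-butyl ester neither lactonises nor leaves its favoured trans position.

Step 16
Reactants: 24 tert-butyl 6-[4-(benzyloxy)-3-methoxyphenyl]-1-oxohexahydro-1H-furo[3,4-c]pyrrole-4-carboxylate
Product: 26 tert-butyl 7-[4-(benzyloxy)-3-methoxyphenyl]-2-oxo-3-oxabicyclo[3.2.0]heptane-6-carboxylate (aryl cis to the ester; both trans to the lactone ring), via 1,1-diazene 25 (not isolated)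
Conditions: PhI(OH)OTs (2.5 equiv), NH2CO2NH4 (8 equiv), CF3CH2OH, 80 °C
Reagents that add atoms: none
Why: Ring contraction of a pyrrolidine by nitrogen extrusion: NH transfer from the hypervalent iodine reagent gives the 1,1-diazene, N2 is lost, and the benzylic/α-ester 1,4-diradical recombines faster than it rotates, so the 2,5-cis aryl/ester relation becomes the cis-1,2 relation on the cyclobutane.

Step 17
Reactants: 26 tert-butyl 7-[4-(benzyloxy)-3-methoxyphenyl]-2-oxo-3-oxabicyclo[3.2.0]heptane-6-carboxylate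
Product: 27 tert-butyl 7-[4-(benzyloxy)-3-methoxyphenyl]-1-methyl-2-oxo-3-oxabicyclo[3.2.0]heptane-6-carboxylate
Conditions: LiN(SiMe3)2 (1.05 equiv), THF, −78 °C; MeI, −78 to −40 °C
Reagents that add atoms: iodomethane, CI
Why: Enolate alkylation: the lactone α-proton is the most acidic C–H (lactones are more acidic than acyclic esters, and the tert-butyl ester is hindered), and the bicyclic enolate can only be methylated on the face that keeps the γ-lactone cis-fused, which puts the methyl group cis to the aryl group.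

Step 18
Reactants: 27 tert-butyl 7-[4-(benzyloxy)-3-methoxyphenyl]-1-methyl-2-oxo-3-oxabicyclo[3.2.0]heptane-6-carboxylate
Product: 29 3-tert-butyl 1-(prop-2-en-1-yl) 2-[4-(benzyloxy)-3-methoxyphenyl]-4-(hydroxymethyl)-1-methylcyclobutane-1,3-dicarboxylate (ring configuration as in 42), via potassium hydroxy carboxylate 28 (not isolated)
Conditions: KOH (1.05 equiv), THF/H2O, rt; evaporate; allyl bromide, DMF, 0 °C to rt; used at once
Reagents that add atoms: potassium hydroxide, [K+].[OH-]; allyl bromide, C=CCBr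
Why: Saponification of the γ-lactone and SN2 O-alkylation of the carboxylate trap the open form as an allyl ester, which can later be removed under neutral conditions independently of the tert-butyl ester and whose neopentyl-type carbonyl relactonises only slowly.

Step 19
Reactants: 29 3-tert-butyl 1-(prop-2-en-1-yl) 2-[4-(benzyloxy)-3-methoxyphenyl]-4-(hydroxymethyl)-1-methylcyclobutane-1,3-dicarboxylate
Product: 30 3-tert-butyl 1-(prop-2-en-1-yl) 2-[4-(benzyloxy)-3-methoxyphenyl]-4-formyl-1-methylcyclobutane-1,3-dicarboxylate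
Conditions: Dess–Martin periodinane, NaHCO3, CH2Cl2, 0 °C
Reagents that add atoms: none
Why: Buffered Dess–Martin oxidation of the primary alcohol is fast and non-basic, so the alcohol is consumed before it can lactonise and the α-centre of the aldehyde is not epimerised.

Step 20
Reactants: 30 3-tert-butyl 1-(prop-2-en-1-yl) 2-[4-(benzyloxy)-3-methoxyphenyl]-4-formyl-1-methylcyclobutane-1,3-dicarboxylate
Product: 31 3-tert-butyl 1-(prop-2-en-1-yl) 2-[4-(benzyloxy)-3-methoxyphenyl]-4-ethenyl-1-methylcyclobutane-1,3-dicarboxylate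
Conditions: Ph3PCH3Br, KN(SiMe3)2, THF, −78 to 0 °C
Reagents that add atoms: methyltriphenylphosphonium bromide, C[P+](c1ccccc1)(c1ccccc1)c1ccccc1.[Br-]
Why: Wittig methylenation at low temperature with a salt-free ylide converts the aldehyde to the vinyl group faster than the ylide deprotonates the α-carbon, and both hindered esters are inert to the ylide.

Step 21
Reactants: 32 tert-butyl acetoacetate
Product: 33 tert-butyl (E)-3-{[(trifluoromethyl)sulfonyl]oxy}but-2-enoate
Conditions: Tf2O, aqueous (CH3)4NOH, hexanes, 5 °C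
Reagents that add atoms: trifluoromethanesulfonic anhydride, O=S(=O)(OS(=O)(=O)C(F)(F)F)C(F)(F)F
Why: O-Triflation of the non-chelated enolate (tetramethylammonium counter-ion) gives the E-enol triflate, with the triflate trans to the ester.

**Assembly**

Step 22
Reactants: 31 3-tert-butyl 1-(prop-2-en-1-yl) 2-[4-(benzyloxy)-3-methoxyphenyl]-4-ethenyl-1-methylcyclobutane-1,3-dicarboxylate
Product: 34 2-[4-(benzyloxy)-3-methoxyphenyl]-3-(tert-butoxycarbonyl)-4-ethenyl-1-methylcyclobutane-1-carboxylic acid (ring configuration as in 42)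
Conditions: Pd(PPh3)4 (5 mol%), morpholine (5 equiv), THF, rt; aqueous KHSO4 work-up
Reagents that add atoms: none
Why: Tsuji–Trost deallylation: zerovalent palladium ionises the allyl ester to a π-allyl complex and morpholine captures the allyl group, while the unactivated vinyl group, the tert-butyl ester and the benzyl ether are inert.

Step 23
Reactants: 34 2-[4-(benzyloxy)-3-methoxyphenyl]-3-(tert-butoxycarbonyl)-4-ethenyl-1-methylcyclobutane-1-carboxylic acid; 15 (4R,4aS,6S,7S,7aR)-2,4,7-trimethyloctahydro-1H-cyclopenta[c]pyridin-6-ol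
Product: 35 3-tert-butyl 1-[(4R,4aS,6R,7S,7aR)-2,4,7-trimethyloctahydro-1H-cyclopenta[c]pyridin-6-yl] 2-[4-(benzyloxy)-3-methoxyphenyl]-4-ethenyl-1-methylcyclobutane-1,3-dicarboxylate (ring configuration as in 42)
Conditions: PPh3 (1.5 equiv), DIAD (1.5 equiv), THF, 0 °C to rt; acid–base extraction
Reagents that add atoms: none
Why: Mitsunobu esterification: PPh3/DIAD turn the C6 hydroxyl of 15 into an alkoxyphosphonium leaving group, which the carboxylate displaces with inversion (6S alcohol to 6R ester); the quaternary acid has no α-hydrogen to epimerise, and this hardest esterification is run on the neutral, amine-free acid.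

Step 24
Reactants: 35 3-tert-butyl 1-[(4R,4aS,6R,7S,7aR)-2,4,7-trimethyloctahydro-1H-cyclopenta[c]pyridin-6-yl] 2-[4-(benzyloxy)-3-methoxyphenyl]-4-ethenyl-1-methylcyclobutane-1,3-dicarboxylate
Product: 36 2-[4-(benzyloxy)-3-methoxyphenyl]-4-ethenyl-3-methyl-3-({[(4R,4aS,6R,7S,7aR)-2,4,7-trimethyloctahydro-1H-cyclopenta[c]pyridin-6-yl]oxy}carbonyl)cyclobutane-1-carboxylic acid (ring configuration as in 42)
Conditions: TFA/CH2Cl2 1:3, 0 °C to rt; evaporate; adjust to the isoelectric pH (phosphate buffer), extract with CHCl3/i-PrOH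
Reagents that add atoms: none
Why: Acidolysis of the tert-butyl ester through the tert-butyl cation uses no base, so the epimerisable carbon α to the C3 carboxyl is not exposed; the secondary alkyl ester, the vinyl group and the aryl benzyl ether survive, and the buffered extraction removes trifluoroacetate, which would compete as a nucleophile in the next step.

Step 25
Reactants: 36 2-[4-(benzyloxy)-3-methoxyphenyl]-4-ethenyl-3-methyl-3-({[(4R,4aS,6R,7S,7aR)-2,4,7-trimethyloctahydro-1H-cyclopenta[c]pyridin-6-yl]oxy}carbonyl)cyclobutane-1-carboxylic acid; 15 (4R,4aS,6S,7S,7aR)-2,4,7-trimethyloctahydro-1H-cyclopenta[c]pyridin-6-ol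
Product: 37 bis[(4R,4aS,6R,7S,7aR)-2,4,7-trimethyloctahydro-1H-cyclopenta[c]pyridin-6-yl] 2-[4-(benzyloxy)-3-methoxyphenyl]-4-ethenyl-1-methylcyclobutane-1,3-dicarboxylate (ring configuration as in 42)
Conditions: PPh3 (1.5 equiv), DIAD (1.5 equiv), THF/CH2Cl2, 0 °C to rt; acid–base extraction
Reagents that add atoms: none
Why: Second Mitsunobu esterification: the carboxylate of the zwitterion displaces the activated C6 oxygen of 15 with inversion (6S alcohol to 6R ester), and because the alcohol and not the acid is activated, C3 keeps its configuration.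

Step 26
Reactants: 37 bis[(4R,4aS,6R,7S,7aR)-2,4,7-trimethyloctahydro-1H-cyclopenta[c]pyridin-6-yl] 2-[4-(benzyloxy)-3-methoxyphenyl]-4-ethenyl-1-methylcyclobutane-1,3-dicarboxylate; 33 tert-butyl (E)-3-{[(trifluoromethyl)sulfonyl]oxy}but-2-enoate
Product: 39 bis[(4R,4aS,6R,7S,7aR)-2,4,7-trimethyloctahydro-1H-cyclopenta[c]pyridin-6-yl] 2-[4-(benzyloxy)-3-methoxyphenyl]-4-[(3E)-5-tert-butoxy-3-methyl-5-oxopent-3-en-1-yl]-1-methylcyclobutane-1,3-dicarboxylate (ring configuration as in 42), via B-alkyl-9-borabicyclononane 38 (not isolated)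
Conditions: 9-BBN (4 equiv), THF, 0 to 60 °C; then 33, Pd(dppf)Cl2 (5 mol%), AsPh3, Cs2CO3, DMF/H2O, rt
Reagents that add atoms: none
Why: Anti-Markovnikov hydroboration of the vinyl group (excess 9-BBN and gentle heating offset reversible complexation by the two tertiary amines) and B-alkyl Suzuki–Miyaura coupling with the enol triflate, which proceeds with retention and so gives the E-trisubstituted enoate.

Step 27
Reactants: 39 bis[(4R,4aS,6R,7S,7aR)-2,4,7-trimethyloctahydro-1H-cyclopenta[c]pyridin-6-yl] 2-[4-(benzyloxy)-3-methoxyphenyl]-4-[(3E)-5-tert-butoxy-3-methyl-5-oxopent-3-en-1-yl]-1-methylcyclobutane-1,3-dicarboxylate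
Product: 40 bis[(4R,4aS,6R,7S,7aR)-2,4,7-trimethyloctahydro-1H-cyclopenta[c]pyridin-6-yl] 2-[4-(benzyloxy)-3-methoxyphenyl]-4-[(3E)-4-carboxy-3-methylbut-3-en-1-yl]-1-methylcyclobutane-1,3-dicarboxylate (ring configuration as in 42)
Conditions: TFA/CH2Cl2 1:3, 0 °C to rt; evaporate; adjust to the isoelectric pH (carbonate buffer), extract with CHCl3/i-PrOH
Reagents that add atoms: none
Why: Acidolysis of the remaining tert-butyl ester through the tert-butyl cation leaves the two secondary alkyl esters, the conjugated trisubstituted alkene and the aryl benzyl ether intact, and the buffered extraction again removes trifluoroacetate before the last esterification.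

Step 28
Reactants: 40 bis[(4R,4aS,6R,7S,7aR)-2,4,7-trimethyloctahydro-1H-cyclopenta[c]pyridin-6-yl] 2-[4-(benzyloxy)-3-methoxyphenyl]-4-[(3E)-4-carboxy-3-methylbut-3-en-1-yl]-1-methylcyclobutane-1,3-dicarboxylate; 15 (4R,4aS,6S,7S,7aR)-2,4,7-trimethyloctahydro-1H-cyclopenta[c]pyridin-6-ol
Product: 41 O-benzyl ether of the target (tris-ester)
Conditions: PPh3 (1.5 equiv), DIAD (1.5 equiv), THF/CH2Cl2, 0 °C to rt; acid–base extraction
Reagents that add atoms: none
Why: Third Mitsunobu esterification: the unhindered enoate carboxylate displaces the activated C6 oxygen of 15 with inversion, completing the three 6R esters without touching the alkene geometry.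

Step 29
Reactants: 41 O-benzyl ether of the target
Product: 42 CNP0251577.3
Conditions: BCl3 (excess), C6HMe5, CH2Cl2, −78 °C; MeOH quench
Reagents that add atoms: none
Why: BCl3 with pentamethylbenzene as cation scavenger cleaves the aryl benzyl ether at low temperature without touching the esters, the trisubstituted enoate or the aryl methyl ether; the excess covers complexation by the three amines.

**Compound list**

1 | tert-butyl glycinate | NCC(=O)OC(C)(C)C | starting material
2 | 2,3-dichloroprop-1-ene | C=C(Cl)CCl | starting material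
3 | tert-butyl N-(2-chloroprop-2-en-1-yl)glycinate | C=C(Cl)CNCC(=O)OC(C)(C)C | intermediate (not isolated)
4 | tert-butyl N-(2-chloroprop-2-en-1-yl)-N-(methoxycarbonyl)glycinate | C=C(Cl)CN(CC(=O)OC(C)(C)C)C(=O)OC | intermediate
5 | N-(2-chloroprop-2-en-1-yl)-N-(methoxycarbonyl)glycine | C=C(Cl)CN(CC(=O)O)C(=O)OC | intermediate
6 | 1-(furan-2-yl)ethanol (racemic) | CC(O)c1ccco1 | starting material
7 | trans-4-hydroxy-5-methylcyclopent-2-en-1-one (racemic, one enantiomer drawn) | O=C1C=C[C@@H](O)[C@@H]1C | intermediate (not isolated)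
8 | rac-4-hydroxy-2-methylcyclopent-2-en-1-one | CC1=CC(O)CC1=O | intermediate
9 | (S)-4-hydroxy-2-methylcyclopent-2-en-1-one | CC1=C[C@@H](O)CC1=O | intermediate
10 | (S)-4-[(tert-butyldimethylsilyl)oxy]-2-methylcyclopent-2-en-1-one | CC1=C[C@@H](O[Si](C)(C)C(C)(C)C)CC1=O | intermediate
11 | methyl N-(2-chloroprop-2-en-1-yl)-N-{[(1R,2S,5S)-2-[(tert-butyldimethylsilyl)oxy]-5-methyl-4-oxocyclopentyl]methyl}carbamate | O=C1C[C@H](O[Si](C)(C)C(C)(C)C)[C@@H](CN(CC(Cl)=C)C(=O)OC)[C@@H]1C | intermediate
12 | methyl N-(2-chloroprop-2-en-1-yl)-N-{[(1R,5S)-5-methyl-4-oxocyclopent-2-en-1-yl]methyl}carbamate | O=C1C=C[C@@H](CN(CC(Cl)=C)C(=O)OC)[C@@H]1C | intermediate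
13 | methyl 4-chloro-4,7-dimethyl-6-oxooctahydro-2H-cyclopenta[c]pyridine-2-carboxylate (cis-fused, both C4 epimers) | O=C1C[C@@H]2[C@@H](CN(C(=O)OC)CC2(C)Cl)[C@@H]1C | intermediate
14 | methyl (4R,4aS,7S,7aR)-4,7-dimethyl-6-oxooctahydro-2H-cyclopenta[c]pyridine-2-carboxylate | O=C1C[C@@H]2[C@@H](CN(C(=O)OC)C[C@@H]2C)[C@@H]1C | intermediate
15 | (4R,4aS,6S,7S,7aR)-2,4,7-trimethyloctahydro-1H-cyclopenta[c]pyridin-6-ol | O[C@H]1C[C@@H]2[C@@H](CN(C)C[C@@H]2C)[C@@H]1C | intermediate
16 | vanillin | COc1cc(C=O)ccc1O | starting material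
17 | 4-(benzyloxy)-3-methoxybenzaldehyde | COc1cc(C=O)ccc1OCc1ccccc1 | intermediate
18 | tert-butyl (E)-N-[4-(benzyloxy)-3-methoxybenzylidene]glycinate | COc1cc(/C=N/CC(=O)OC(C)(C)C)ccc1OCc1ccccc1 | intermediate
19 | (tert-butyldimethylsilyloxy)acetaldehyde | CC(C)(C)[Si](C)(C)OCC=O | starting material
20 | methyl (triphenyl-λ5-phosphanylidene)acetate | COC(=O)C=P(c1ccccc1)(c1ccccc1)c1ccccc1 | starting material
21 | methyl (E)-4-[(tert-butyldimethylsilyl)oxy]but-2-enoate | CC(C)(C)[Si](C)(C)OC/C=C/C(=O)OC | intermediate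
22 | 2-tert-butyl 4-methyl (2R,3R,4R,5S)-5-[4-(benzyloxy)-3-methoxyphenyl]-3-{[(tert-butyldimethylsilyl)oxy]methyl}pyrrolidine-2,4-dicarboxylate | N1[C@@H](C(=O)OC(C)(C)C)[C@H](CO[Si](C)(C)C(C)(C)C)[C@@H](C(=O)OC)[C@H]1c1ccc(OCc2ccccc2)c(OC)c1 | intermediate
23 | 2-tert-butyl 4-methyl (2R,3R,4R,5S)-5-[4-(benzyloxy)-3-methoxyphenyl]-3-(hydroxymethyl)pyrrolidine-2,4-dicarboxylate | N1[C@@H](C(=O)OC(C)(C)C)[C@H](CO)[C@@H](C(=O)OC)[C@H]1c1ccc(OCc2ccccc2)c(OC)c1 | intermediate (not isolated)
24 | tert-butyl 6-[4-(benzyloxy)-3-methoxyphenyl]-1-oxohexahydro-1H-furo[3,4-c]pyrrole-4-carboxylate (cis-fused; aryl cis to the ester; both trans to the lactone ring) | N1[C@@H](C(=O)OC(C)(C)C)[C@@H]2COC(=O)[C@@H]2[C@H]1c1ccc(OCc3ccccc3)c(OC)c1 | intermediate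
25 | 1,1-diazene (N-nitrene) of 24 | [N-]=[N+]1[C@@H](C(=O)OC(C)(C)C)[C@@H]2COC(=O)[C@@H]2[C@H]1c1ccc(OCc3ccccc3)c(OC)c1 | intermediate (not isolated)
26 | tert-butyl 7-[4-(benzyloxy)-3-methoxyphenyl]-2-oxo-3-oxabicyclo[3.2.0]heptane-6-carboxylate (aryl cis to the ester; both trans to the lactone ring) | O=C1OC[C@H]2[C@H](C(=O)OC(C)(C)C)[C@H](c3ccc(OCc4ccccc4)c(OC)c3)[C@@H]12 | intermediate
27 | tert-butyl 7-[4-(benzyloxy)-3-methoxyphenyl]-1-methyl-2-oxo-3-oxabicyclo[3.2.0]heptane-6-carboxylate (methyl cis to aryl) | O=C1OC[C@H]2[C@H](C(=O)OC(C)(C)C)[C@H](c3ccc(OCc4ccccc4)c(OC)c3)[C@@]12C | intermediate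
28 | potassium 2-[4-(benzyloxy)-3-methoxyphenyl]-3-(tert-butoxycarbonyl)-4-(hydroxymethyl)-1-methylcyclobutane-1-carboxylate | COc1cc([C@H]2[C@@H](C(=O)OC(C)(C)C)[C@H](CO)[C@]2(C)C(=O)[O-])ccc1OCc1ccccc1.[K+] | intermediate (not isolated)
29 | 3-tert-butyl 1-(prop-2-en-1-yl) 2-[4-(benzyloxy)-3-methoxyphenyl]-4-(hydroxymethyl)-1-methylcyclobutane-1,3-dicarboxylate | COc1cc([C@H]2[C@@H](C(=O)OC(C)(C)C)[C@H](CO)[C@]2(C)C(=O)OCC=C)ccc1OCc1ccccc1 | intermediate
30 | 3-tert-butyl 1-(prop-2-en-1-yl) 2-[4-(benzyloxy)-3-methoxyphenyl]-4-formyl-1-methylcyclobutane-1,3-dicarboxylate | COc1cc([C@H]2[C@@H](C(=O)OC(C)(C)C)[C@H](C=O)[C@]2(C)C(=O)OCC=C)ccc1OCc1ccccc1 | intermediate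
31 | 3-tert-butyl 1-(prop-2-en-1-yl) 2-[4-(benzyloxy)-3-methoxyphenyl]-4-ethenyl-1-methylcyclobutane-1,3-dicarboxylate | COc1cc([C@H]2[C@@H](C(=O)OC(C)(C)C)[C@H](C=C)[C@]2(C)C(=O)OCC=C)ccc1OCc1ccccc1 | intermediate
32 | tert-butyl acetoacetate | CC(=O)CC(=O)OC(C)(C)C | starting material
33 | tert-butyl (E)-3-{[(trifluoromethyl)sulfonyl]oxy}but-2-enoate | C/C(OS(=O)(=O)C(F)(F)F)=C\C(=O)OC(C)(C)C | intermediate
34 | 2-[4-(benzyloxy)-3-methoxyphenyl]-3-(tert-butoxycarbonyl)-4-ethenyl-1-methylcyclobutane-1-carboxylic acid | COc1cc([C@H]2[C@@H](C(=O)OC(C)(C)C)[C@H](C=C)[C@]2(C)C(=O)O)ccc1OCc1ccccc1 | intermediate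
35 | 3-tert-butyl 1-[(4R,4aS,6R,7S,7aR)-2,4,7-trimethyloctahydro-1H-cyclopenta[c]pyridin-6-yl] 2-[4-(benzyloxy)-3-methoxyphenyl]-4-ethenyl-1-methylcyclobutane-1,3-dicarboxylate | COc1cc([C@H]2[C@@H](C(=O)OC(C)(C)C)[C@H](C=C)[C@]2(C)C(=O)O[C@@H]2C[C@@H]3[C@@H](CN(C)C[C@@H]3C)[C@@H]2C)ccc1OCc1ccccc1 | intermediate
36 | 2-[4-(benzyloxy)-3-methoxyphenyl]-4-ethenyl-3-methyl-3-({[(4R,4aS,6R,7S,7aR)-2,4,7-trimethyloctahydro-1H-cyclopenta[c]pyridin-6-yl]oxy}carbonyl)cyclobutane-1-carboxylic acid | COc1cc([C@H]2[C@@H](C(=O)O)[C@H](C=C)[C@]2(C)C(=O)O[C@@H]2C[C@@H]3[C@@H](CN(C)C[C@@H]3C)[C@@H]2C)ccc1OCc1ccccc1 | intermediate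
37 | bis[(4R,4aS,6R,7S,7aR)-2,4,7-trimethyloctahydro-1H-cyclopenta[c]pyridin-6-yl] 2-[4-(benzyloxy)-3-methoxyphenyl]-4-ethenyl-1-methylcyclobutane-1,3-dicarboxylate | COc1cc([C@H]2[C@@H](C(=O)O[C@@H]3C[C@@H]4[C@@H](CN(C)C[C@@H]4C)[C@@H]3C)[C@H](C=C)[C@]2(C)C(=O)O[C@@H]2C[C@@H]3[C@@H](CN(C)C[C@@H]3C)[C@@H]2C)ccc1OCc1ccccc1 | intermediate
38 | B-alkyl-9-borabicyclo[3.3.1]nonane from 37 (boron on the terminal carbon of the former vinyl group) | COc1cc([C@H]2[C@@H](C(=O)O[C@@H]3C[C@@H]4[C@@H](CN(C)C[C@@H]4C)[C@@H]3C)[C@H](CCB3C4CCCC3CCC4)[C@]2(C)C(=O)O[C@@H]2C[C@@H]3[C@@H](CN(C)C[C@@H]3C)[C@@H]2C)ccc1OCc1ccccc1 | intermediate (not isolated)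
39 | bis[(4R,4aS,6R,7S,7aR)-2,4,7-trimethyloctahydro-1H-cyclopenta[c]pyridin-6-yl] 2-[4-(benzyloxy)-3-methoxyphenyl]-4-[(3E)-5-tert-butoxy-3-methyl-5-oxopent-3-en-1-yl]-1-methylcyclobutane-1,3-dicarboxylate | COc1cc([C@H]2[C@@H](C(=O)O[C@@H]3C[C@@H]4[C@@H](CN(C)C[C@@H]4C)[C@@H]3C)[C@H](CC/C(C)=C/C(=O)OC(C)(C)C)[C@]2(C)C(=O)O[C@@H]2C[C@@H]3[C@@H](CN(C)C[C@@H]3C)[C@@H]2C)ccc1OCc1ccccc1 | intermediate
40 | bis[(4R,4aS,6R,7S,7aR)-2,4,7-trimethyloctahydro-1H-cyclopenta[c]pyridin-6-yl] 2-[4-(benzyloxy)-3-methoxyphenyl]-4-[(3E)-4-carboxy-3-methylbut-3-en-1-yl]-1-methylcyclobutane-1,3-dicarboxylate | COc1cc([C@H]2[C@@H](C(=O)O[C@@H]3C[C@@H]4[C@@H](CN(C)C[C@@H]4C)[C@@H]3C)[C@H](CC/C(C)=C/C(=O)O)[C@]2(C)C(=O)O[C@@H]2C[C@@H]3[C@@H](CN(C)C[C@@H]3C)[C@@H]2C)ccc1OCc1ccccc1 | intermediate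
41 | O-benzyl ether of the target (tris-ester with the 6R amino alcohol units) | COc1cc([C@H]2[C@@H](C(=O)O[C@@H]3C[C@@H]4[C@@H](CN(C)C[C@@H]4C)[C@@H]3C)[C@H](CC/C(C)=C/C(=O)O[C@@H]3C[C@@H]4[C@@H](CN(C)C[C@@H]4C)[C@@H]3C)[C@]2(C)C(=O)O[C@@H]2C[C@@H]3[C@@H](CN(C)C[C@@H]3C)[C@@H]2C)ccc1OCc1ccccc1 | intermediate
42 | CNP0251577.3 | COc1cc([C@H]2[C@@H](C(=O)O[C@@H]3C[C@@H]4[C@@H](CN(C)C[C@@H]4C)[C@@H]3C)[C@H](CC/C(C)=C/C(=O)O[C@@H]3C[C@@H]4[C@@H](CN(C)C[C@@H]4C)[C@@H]3C)[C@]2(C)C(=O)O[C@@H]2C[C@@H]3[C@@H](CN(C)C[C@@H]3C)[C@@H]2C)ccc1O | target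

**Step count and risks**

Total: 29 steps. Longest linear sequence: 17 steps (vanillin to 42: steps 11, 12, 14–20, 22–29).

Three steps most likely to fail:

1. Step 8. Hydrogen-atom transfer may go to the enone instead of the chloroalkene (plain conjugate reduction), or the α-chloro radical may be reduced before it cyclises. The fallback sets out from 10 and 1 and returns at 14; it forms the same C4–C4a bond from a vinyl radical and sets C4 by hydrogenation. Alkylation of 1 with 2,3-dibromopropene and acylation as in step 1 give tert-butyl N-(2-bromoprop-2-en-1-yl)-N-(methoxycarbonyl)glycinate F1, and TFA gives N-(2-bromoprop-2-en-1-yl)-N-(methoxycarbonyl)glycine F2. Photoredox addition to 10 as in step 6 gives methyl N-(2-bromoprop-2-en-1-yl)-N-{[(1R,2S,5S)-2-[(tert-butyldimethylsilyl)oxy]-5-methyl-4-oxocyclopentyl]methyl}carbamate F3, and DBU gives methyl N-(2-bromoprop-2-en-1-yl)-N-{[(1R,5S)-5-methyl-4-oxocyclopent-2-en-1-yl]methyl}carbamate F4. Slow addition of Bu3SnH/AIBN in benzene at 80 °C closes the ring 6-exo to the cis-fused 4-methylidene ketone, methyl 7-methyl-4-methylidene-6-oxooctahydro-2H-cyclopenta[c]pyridine-2-carboxylate F5. Hydrogenation (H2, PtO2, EtOAc) from the convex face then gives 14.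

2. Step 16. The 1,4-diradical may fragment into two alkenes instead of closing, the electron-rich arene may be oxidised by the hypervalent iodine reagent, or ammonia may open the lactone. The fallback sets out from 24 and returns at 26; it makes the diazene stepwise without excess oxidant or ammonia. Nitrosation of 24 (t-BuONO, CH2Cl2) gives the N-nitrosopyrrolidine lactone F6, Zn/AcOH reduces it to the N-aminopyrrolidine lactone F7, and oxidation with HgO in THF at rt generates the 1,1-diazene 25, which loses N2 to give 26.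

3. Step 23. The carboxylate on the quaternary carbon is a hindered nucleophile, so the activated alcohol may eliminate to the cyclopentene or be captured by the hydrazide before it is displaced. The fallback sets out from 15 and 34 and returns at 35; it inverts the alcohol first and then acylates with retention. Mitsunobu reaction of 15 with 4-nitrobenzoic acid gives (4R,4aS,6R,7S,7aR)-2,4,7-trimethyloctahydro-1H-cyclopenta[c]pyridin-6-yl 4-nitrobenzoate F8, and K2CO3/MeOH gives (4R,4aS,6R,7S,7aR)-2,4,7-trimethyloctahydro-1H-cyclopenta[c]pyridin-6-ol F9. Yamaguchi esterification of 34 (2,4,6-trichlorobenzoyl chloride, Et3N, then F9, DMAP, toluene) gives 35.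

**Further compounds**

F1 | step 8 | tert-butyl N-(2-bromoprop-2-en-1-yl)-N-(methoxycarbonyl)glycinate | C=C(Br)CN(CC(=O)OC(C)(C)C)C(=O)OC
F2 | step 8 | N-(2-bromoprop-2-en-1-yl)-N-(methoxycarbonyl)glycine | C=C(Br)CN(CC(=O)O)C(=O)OC
F3 | step 8 | methyl N-(2-bromoprop-2-en-1-yl)-N-{[(1R,2S,5S)-2-[(tert-butyldimethylsilyl)oxy]-5-methyl-4-oxocyclopentyl]methyl}carbamate | O=C1C[C@H](O[Si](C)(C)C(C)(C)C)[C@@H](CN(CC(Br)=C)C(=O)OC)[C@@H]1C
F4 | step 8 | methyl N-(2-bromoprop-2-en-1-yl)-N-{[(1R,5S)-5-methyl-4-oxocyclopent-2-en-1-yl]methyl}carbamate | O=C1C=C[C@@H](CN(CC(Br)=C)C(=O)OC)[C@@H]1C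
F5 | step 8 | methyl 7-methyl-4-methylidene-6-oxooctahydro-2H-cyclopenta[c]pyridine-2-carboxylate (cis-fused, C4a, C7, C7a as in 14) | O=C1C[C@@H]2[C@@H](CN(C(=O)OC)CC2=C)[C@@H]1C
F6 | step 16 | tert-butyl 6-[4-(benzyloxy)-3-methoxyphenyl]-5-nitroso-1-oxohexahydro-1H-furo[3,4-c]pyrrole-4-carboxylate | O=NN1[C@@H](C(=O)OC(C)(C)C)[C@@H]2COC(=O)[C@@H]2[C@H]1c1ccc(OCc3ccccc3)c(OC)c1
F7 | step 16 | tert-butyl 5-amino-6-[4-(benzyloxy)-3-methoxyphenyl]-1-oxohexahydro-1H-furo[3,4-c]pyrrole-4-carboxylate | NN1[C@@H](C(=O)OC(C)(C)C)[C@@H]2COC(=O)[C@@H]2[C@H]1c1ccc(OCc3ccccc3)c(OC)c1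
F8 | step 23 | (4R,4aS,6R,7S,7aR)-2,4,7-trimethyloctahydro-1H-cyclopenta[c]pyridin-6-yl 4-nitrobenzoate | O=C(O[C@@H]1C[C@@H]2[C@@H](CN(C)C[C@@H]2C)[C@@H]1C)c1ccc([N+](=O)[O-])cc1
F9 | step 23 | (4R,4aS,6R,7S,7aR)-2,4,7-trimethyloctahydro-1H-cyclopenta[c]pyridin-6-ol | O[C@@H]1C[C@@H]2[C@@H](CN(C)C[C@@H]2C)[C@@H]1C
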